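**Retrosynthetic overview**

- Ring numbering: O1, C2 (side chain), C3, C4=C5 (CH3 on C5), C6 (CHBr2). The CH2Cl group is taken back to a methyl ester (iBu2AlH reduction, then Appel chlorination).
- Key disconnection: the exocyclic bond from C2 to the quaternary carbon carrying Cl and CH3. It joins two adjacent stereocentres and lies next to O1, so C2 becomes an oxocarbenium carbon (from a C2 methyl acetal) and the quaternary carbon the nucleophilic carbon of the silyl ketene acetal of methyl 2-chloropropanoate.
- The only ring, the dihydropyran, is closed before that through the O1–C2 bond by acid-catalysed cyclisation of a (Z)-configured hydroxy dimethyl acetal; no ring is formed afterwards.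
- The hydroxy acetal comes from oxazaborolidine reduction (sets C6) of a dibromomethyl enone, itself made from LiCHBr2 and the (Z)-enoate of a Still–Gennari olefination of 3,3-dimethoxypropanal.

Key step: step 7

Assumption: in the oxazaborolidine reduction the twisted, α-branched (Z)-alkenyl group is taken as the large ketone substituent and CHBr2 as the small one (as halomethyl groups behave beside sp2 substituents); the carbinol configuration is to be checked (Mosher esters) and the (R)-catalyst used if the sense proves opposite.

**Route**

Step 1
Reactants: 1 methyl 3,3-dimethoxypropanoate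
Product: 2 3,3-dimethoxypropanal
Conditions: iBu2AlH (1.05 equiv), CH2Cl2, –78 °C; MeOH, aq. potassium sodium tartrate; used crude at once
Reagents that add atoms: none
Why: Partial ester reduction with iBu2AlH stops at the aldehyde because the tetrahedral aluminium hemiacetal survives at –78 °C until work-up, and immediate use avoids loss of methanol from this β-alkoxy aldehyde.

Step 2
Reactants: 2 3,3-dimethoxypropanal; 3 ethyl 2-[bis(2,2,2-trifluoroethoxy)phosphoryl]propanoate
Product: 4 ethyl (2Z)-5,5-dimethoxy-2-methylpent-2-enoate
Conditions: 3, KN(SiMe3)2, 18-crown-6, THF, –78 °C; then 2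
Reagents that add atoms: none
Why: Still–Gennari variant of the Horner–Wadsworth–Emmons olefination, in which the trifluoroethyl phosphonate with a dissociated potassium counter-ion eliminates from the kinetic adduct and should give the (Z)-trisubstituted enoate, placing the ester carbon (future C6) and the CH2 group (future C3) cis as the ring requires.

Step 3
Reactants: 4 ethyl (2Z)-5,5-dimethoxy-2-methylpent-2-enoate; 5 dibromomethane
Product: 7 (3Z)-1,1-dibromo-6,6-dimethoxy-3-methylhex-3-en-2-one, via dibromomethyllithium 6 (not isolated)
Conditions: 5, lithium 2,2,6,6-tetramethylpiperidide (2.1 equiv), THF, –90 °C; then 4, –90 to –78 °C; HCl/EtOH quench at –78 °C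
Reagents that add atoms: none
Why: Acylation of the carbenoid by the ester (first stage of the Kowalski homologation), in which LiCHBr2 adds 1,2 to the hindered enoate carbonyl, the ketone released is held as its enolate by the second equivalent of base against over-addition, and the cold acid quench frees the dibromomethyl ketone without isomerising the (Z)-alkene.

Step 4
Reactants: 7 (3Z)-1,1-dibromo-6,6-dimethoxy-3-methylhex-3-en-2-one
Product: 8 (2S,3Z)-1,1-dibromo-6,6-dimethoxy-3-methylhex-3-en-2-ol
Conditions: (S)-1-methyl-3,3-diphenyltetrahydro-1H,3H-pyrrolo[1,2-c][1,3,2]oxazaborole [(S)-Me-CBS, 0.2 equiv], catecholborane, toluene, –78 °C; MeOH, pH 7 buffer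
Reagents that add atoms: none
Why: Corey–Bakshi–Shibata reduction, in which the oxazaborolidine binds the carbonyl oxygen on the side of the CHBr2 group and delivers hydride to the Re face of the carbonyl, which should give the (S)-carbinol (future C6) by 1,2-reduction, while the neutral work-up keeps the dibromomethyl carbinol from closing to a bromo epoxide.

Step 5
Reactants: 8 (2S,3Z)-1,1-dibromo-6,6-dimethoxy-3-methylhex-3-en-2-ol
Product: 9 (6S)-6-(dibromomethyl)-2-methoxy-5-methyl-3,6-dihydro-2H-pyran (both C2 anomers)
Conditions: pyridinium p-toluenesulfonate (0.1 equiv), CH2Cl2, 4 Å molecular sieves, rt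
Reagents that add atoms: none
Why: Acid-catalysed intramolecular transacetalisation, in which the (Z)-alkene holds the hydroxyl within reach of the acetal carbon so that the 6-membered cyclic acetal forms with loss of methanol, no bond to C6 is broken, and the electron-poor allylic C6–O bond should not ionise under this mild acid.

Step 6
Reactants: 10 methyl 2-chloropropanoate (racemic)
Product: 11 2-chloro-1-methoxy-1-(trimethylsilyloxy)prop-1-ene (E/Z mixture)
Conditions: LiN(iPr)2 and Me3SiCl premixed, THF, –78 °C; then 10; to rt; distillation
Reagents that add atoms: chlorotrimethylsilane, C[Si](C)(C)Cl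
Why: O-silylation of an ester enolate under internal-quench conditions, so that the lithium enolate of the α-chloro ester is trapped by Me3SiCl as it forms and before Darzens-type self-condensation, the E/Z composition being irrelevant because both oxygens end in the ester.

Step 7
Reactants: 9 (6S)-6-(dibromomethyl)-2-methoxy-5-methyl-3,6-dihydro-2H-pyran; 11 2-chloro-1-methoxy-1-(trimethylsilyloxy)prop-1-ene
Product: 13 methyl (2R)-2-chloro-2-[(2S,6S)-6-(dibromomethyl)-5-methyl-3,6-dihydro-2H-pyran-2-yl]propanoate, via oxocarbenium ion 12 (not isolated)
Conditions: 11 (2 equiv), Me3SiOSO2CF3 (0.2 equiv), CH2Cl2, –78 °C; aq. NaHCO3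
Reagents that add atoms: none
Why: Me3SiOSO2CF3 removes the methoxy group of either anomer of 9 as MeOSiMe3 to leave the cyclic C2 oxocarbenium ion 12, the nucleophilic carbon of 11 adds to C2, and silyl transfer from the resulting silyloxocarbenium ion regenerates the Lewis acid, which is the Mukaiyama-type (Noyori) addition of silyl ketene acetals to acetal-derived oxocarbenium ions of 2-alkoxy pyrans. No ring is closed; one C–C bond (C2 to the chlorine-bearing carbon) and two stereocentres are formed. C2 is set by substrate control: allylic 1,2-strain with the C5 methyl should hold the C6 CHBr2 group pseudo-axial on the nearly flat ring, so the bulky nucleophile enters the Re face of C2, anti to that group, giving the 2,6-trans ring. The quaternary carbon is set by the relative topicity of an open transition state with C–Cl antiperiplanar to the C2=O1 bond and the methyl group in the free sector beside the C2–H, which pairs the Re face of C2 with the Re face of the nucleophile. The step needs 2,6-trans facial selectivity, secured by the C6 substituent, and like topicity at the quaternary carbon, which rests only on this conformational preference and is the weaker element, the epimer being removable by chromatography. Fast capture by the ketene acetal at –78 °C should outrun loss of the allylic C3 proton from 12.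

Step 8
Reactants: 13 methyl (2R)-2-chloro-2-[(2S,6S)-6-(dibromomethyl)-5-methyl-3,6-dihydro-2H-pyran-2-yl]propanoate
Product: 14 (2S)-2-chloro-2-[(2S,6S)-6-(dibromomethyl)-5-methyl-3,6-dihydro-2H-pyran-2-yl]propan-1-ol
Conditions: iBu2AlH (2.5 equiv), CH2Cl2, –78 to 0 °C; aq. potassium sodium tartrate
Reagents that add atoms: none
Why: Ester reduction with iBu2AlH to the primary alcohol, which should leave the tertiary C–Cl bond, the CHBr2 group and the ring alkene untouched at low temperature and affects no stereocentre (the descriptor of the chlorinated carbon changes to S only through the priority rules).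

Step 9
Reactants: 14 (2S)-2-chloro-2-[(2S,6S)-6-(dibromomethyl)-5-methyl-3,6-dihydro-2H-pyran-2-yl]propan-1-ol
Product: 15 (2S,6S)-6-(dibromomethyl)-2-[(2R)-1,2-dichloropropan-2-yl]-5-methyl-3,6-dihydro-2H-pyran
Conditions: PPh3, CCl4 (solvent), 70 °C
Reagents that add atoms: tetrachloromethane, ClC(Cl)(Cl)Cl
Why: Appel reaction, in which the alkoxyphosphonium salt is displaced by chloride in an SN2 step at the primary carbon, a process known to tolerate neopentyl-type alcohols on heating because the quaternary neighbour offers no β-hydrogen for elimination, and the adjacent stereocentre is not a reacting centre.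

**Compound list**

1 | methyl 3,3-dimethoxypropanoate | COC(CC(=O)OC)OC | starting material
2 | 3,3-dimethoxypropanal | COC(CC=O)OC | intermediate
3 | ethyl 2-[bis(2,2,2-trifluoroethoxy)phosphoryl]propanoate | CCOC(=O)C(C)P(=O)(OCC(F)(F)F)OCC(F)(F)F | starting material
4 | ethyl (2Z)-5,5-dimethoxy-2-methylpent-2-enoate | CCOC(=O)/C(C)=C\CC(OC)OC | intermediate
5 | dibromomethane | BrCBr | starting material
6 | dibromomethyllithium (formed in the flask, not isolated) | [Li]C(Br)Br | intermediate
7 | (3Z)-1,1-dibromo-6,6-dimethoxy-3-methylhex-3-en-2-one | BrC(Br)C(=O)/C(C)=C\CC(OC)OC | intermediate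
8 | (2S,3Z)-1,1-dibromo-6,6-dimethoxy-3-methylhex-3-en-2-ol | BrC(Br)[C@@H](O)/C(C)=C\CC(OC)OC | intermediate
9 | (6S)-6-(dibromomethyl)-2-methoxy-5-methyl-3,6-dihydro-2H-pyran (both C2 anomers) | CC1=CCC(OC)O[C@@H]1C(Br)Br | intermediate
10 | methyl 2-chloropropanoate (racemic) | COC(=O)C(C)Cl | starting material
11 | 2-chloro-1-methoxy-1-(trimethylsilyloxy)prop-1-ene (E/Z mixture) | CC(Cl)=C(OC)O[Si](C)(C)C | intermediate
12 | (6S)-6-(dibromomethyl)-5-methyl-3,6-dihydro-2H-pyran-2-ylium, the C2 oxocarbenium ion (triflate counter-ion; formed in the flask, not isolated) | CC1=CCC=[O+][C@@H]1C(Br)Br | intermediate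
13 | methyl (2R)-2-chloro-2-[(2S,6S)-6-(dibromomethyl)-5-methyl-3,6-dihydro-2H-pyran-2-yl]propanoate | CC1=CC[C@@H]([C@@](C)(Cl)C(=O)OC)O[C@@H]1C(Br)Br | intermediate
14 | (2S)-2-chloro-2-[(2S,6S)-6-(dibromomethyl)-5-methyl-3,6-dihydro-2H-pyran-2-yl]propan-1-ol | CC1=CC[C@@H]([C@@](C)(Cl)CO)O[C@@H]1C(Br)Br | intermediate
15 | (2S,6S)-6-(dibromomethyl)-2-[(2R)-1,2-dichloropropan-2-yl]-5-methyl-3,6-dihydro-2H-pyran | CC1=CC[C@@H]([C@@](C)(Cl)CCl)O[C@@H]1C(Br)Br | target

**Step count**

Total: 9 steps. Longest linear sequence: 8 steps (steps 1–5 and 7–9); step 6 is the one-step side branch.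

**Steps most likely to fail**

Step 7. The open transition state may not discriminate well between the two faces of the ketene acetal carbon, giving incomplete control at the quaternary carbon, and proton loss from C3 of the oxocarbenium ion may compete.

Step 4. The two ketone substituents are of similar effective size, so facial selection by the catalyst may be low or opposite in sense, and uncatalysed reduction may erode it further. Fallback, setting out from 7:
- Reduction with NaBH4/CeCl3·7H2O (MeOH, –78 °C) gives the racemic alcohol (3Z)-1,1-dibromo-6,6-dimethoxy-3-methylhex-3-en-2-ol F1.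
- Esterification with (S)-O-methylmandelic acid (N,N'-dicyclohexylcarbodiimide, 4-(dimethylamino)pyridine cat., CH2Cl2, 0 °C) gives the two diastereomeric esters, (2S,3Z)-1,1-dibromo-6,6-dimethoxy-3-methylhex-3-en-2-yl (2S)-2-methoxy-2-phenylacetate F2 and its (2R,3Z) diastereomer F3. They are separated by chromatography, and their 1H NMR shift differences also allow the carbinol configuration to be assigned.
- F2 is cleaved with iBu2AlH (CH2Cl2, –78 °C), a non-basic method chosen to protect the dibromomethyl carbinol, and the route is rejoined at 8.

Step 9. Displacement at the neopentyl-type carbon may be slow, which leaves time for participation of the neighbouring chlorine (scrambling of the quaternary centre) or for attack of the phosphine on the CHBr2 group. Fallback, setting out from 14: the alcohol is converted with (CF3SO2)2O and pyridine (CH2Cl2, –78 °C) into (2S)-2-chloro-2-[(2S,6S)-6-(dibromomethyl)-5-methyl-3,6-dihydro-2H-pyran-2-yl]propyl trifluoromethanesulfonate F4. The far better leaving group is then displaced by LiCl in DMF at room temperature, arriving at 15.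

**Further compounds**

F1 | step 4 | racemic (3Z)-1,1-dibromo-6,6-dimethoxy-3-methylhex-3-en-2-ol | BrC(Br)C(O)/C(C)=C\CC(OC)OC
F2 | step 4 | (2S,3Z)-1,1-dibromo-6,6-dimethoxy-3-methylhex-3-en-2-yl (2S)-2-methoxy-2-phenylacetate | CO[C@H](C(=O)O[C@H](C(Br)Br)/C(C)=C\CC(OC)OC)c1ccccc1
F3 | step 4 | (2R,3Z)-1,1-dibromo-6,6-dimethoxy-3-methylhex-3-en-2-yl (2S)-2-methoxy-2-phenylacetate | CO[C@H](C(=O)O[C@@H](C(Br)Br)/C(C)=C\CC(OC)OC)c1ccccc1
F4 | step 9 | (2S)-2-chloro-2-[(2S,6S)-6-(dibromomethyl)-5-methyl-3,6-dihydro-2H-pyran-2-yl]propyl trifluoromethanesulfonate | CC1=CC[C@@H]([C@@](C)(Cl)COS(=O)(=O)C(F)(F)F)O[C@@H]1C(Br)Br
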